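**Retrosynthetic overview**
- The target comes from a hydroxyl-directed reduction of the ring A α-hydroxy ketone, which sets the secondary carbinol of the trans-diaxial diol.
- Key disconnection: the bond between ring A and the allylic CH2, made by a palladium-catalysed allylic alkylation (Tsuji–Trost) of a ring A silyl enol ether with a ring B 2-substituted allyl carbonate that already carries the syn-bromohydrin.
- Ring B piece: the (R)-methyl ketone is homologated to an epoxide and isomerised to the allylic alcohol; the syn-bromohydrin is installed by a new selenium-redox-catalysed syn-oxybromination.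
- Ring A piece: the (S)-limonene-type diene is taken through epoxide, trans-diaxial diol and α-ketol to the bis-silyl enol ether.
- Ring order: both cyclohexene rings are made first and separately, by enantiomeric organocatalytic Diels–Alder reactions of isoprene with acrolein (ring A from the (S)-adduct, ring B from the (R)-adduct); no ring is formed later.

**Route**

Step 1
Reactants: 1 isoprene (2-methylbuta-1,3-diene); 2 acrolein (prop-2-enal)
Product: 3 (1S)-4-methylcyclohex-3-ene-1-carbaldehyde
Conditions: (5R)-5-benzyl-2,2,3-trimethylimidazolidin-4-one·HCl (10 mol%), MeCN/H2O 95:5, 23 °C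
Reagents that add atoms: none
Why: Iminium-ion organocatalytic Diels–Alder reaction; the 2-methyl group of the diene gives the 1,4 ("para") adduct and the benzyl group of the (5R)-catalyst shields one face of the (E)-iminium ion, so the diene adds to the open face and sets the (S) centre (about 90% ee, raised later at crystalline diol 8).

Step 2
Reactants: 3 (1S)-4-methylcyclohex-3-ene-1-carbaldehyde
Product: 4 1-[(1S)-4-methylcyclohex-3-en-1-yl]ethan-1-ol (both carbinol epimers)
Conditions: MeMgBr, Et2O, −78 to 0 °C; then aq NH4Cl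
Reagents that add atoms: methylmagnesium bromide, C[Mg]Br
Why: Grignard 1,2-addition to the aldehyde; the new carbinol centre is unselective but is erased in step 3.

Step 3
Reactants: 4 1-[(1S)-4-methylcyclohex-3-en-1-yl]ethan-1-ol
Product: 5 1-[(1S)-4-methylcyclohex-3-en-1-yl]ethan-1-one
Conditions: Pr4N[RuO4] (5 mol%), NMO, 4 Å MS, CH2Cl2, 23 °C
Reagents that add atoms: none
Why: Ley–Griffith oxidation under neutral conditions gives the methyl ketone without epimerising the α centre or touching the alkene.

Step 4
Reactants: 5 1-[(1S)-4-methylcyclohex-3-en-1-yl]ethan-1-one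
Product: 6 (4S)-1-methyl-4-(prop-1-en-2-yl)cyclohex-1-ene [(S)-limonene]
Conditions: Ph3PCH3Br, KOtBu, THF, 0 °C, then 5, 0 to 23 °C
Reagents that add atoms: methyltriphenylphosphonium bromide, C[P+](c1ccccc1)(c1ccccc1)c1ccccc1.[Br-]
Why: Wittig methylenation; at 0 °C the ylide adds to the carbonyl faster than it enolises the ketone, so the stereocentre is kept.

Step 5
Reactants: 6 (4S)-1-methyl-4-(prop-1-en-2-yl)cyclohex-1-ene
Product: 8 (1R,2R,4S)-1-methyl-4-(prop-1-en-2-yl)cyclohexane-1,2-diol, via limonene 1,2-oxide 7 (not isolated)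
Conditions: mCPBA (1.05 equiv), CH2Cl2, 0 °C; then 0.05 M H2SO4, THF/H2O 1:1, 0 to 23 °C; recrystallise
Reagents that add atoms: meta-chloroperoxybenzoic acid, OOC(=O)c1cccc(Cl)c1; water, O
Why: Prilezhaev epoxidation picks the electron-rich trisubstituted ring alkene over the isopropenyl group, and acid hydrolysis opens both epoxide epimers trans-diaxially (Fürst–Plattner rule) to the same diol, with the tertiary OH cis and the secondary OH trans to the isopropenyl group; recrystallisation raises the enantiomeric purity.

Step 6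
Reactants: 8 (1R,2R,4S)-1-methyl-4-(prop-1-en-2-yl)cyclohexane-1,2-diol
Product: 9 (2R,5S)-2-hydroxy-2-methyl-5-(prop-1-en-2-yl)cyclohexan-1-one
Conditions: IBX (1.5 equiv), DMSO, 23 °C
Reagents that add atoms: none
Why: IBX oxidation turns the secondary alcohol of the 1,2-diol into the ketone without glycol cleavage; the tertiary alcohol is inert, so the tertiary carbinol centre from step 5 is kept.

Step 7
Reactants: 9 (2R,5S)-2-hydroxy-2-methyl-5-(prop-1-en-2-yl)cyclohexan-1-one
Product: 10 trimethyl({(3S,6R)-6-methyl-3-(prop-1-en-2-yl)-6-[(trimethylsilyl)oxy]cyclohex-1-en-1-yl}oxy)silane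
Conditions: TMSOTf (2.4 equiv), Et3N (3.5 equiv), CH2Cl2, −78 to 0 °C
Reagents that add atoms: trimethylsilyl trifluoromethanesulfonate, C[Si](C)(C)OS(=O)(=O)C(F)(F)F
Why: Soft enolisation and silylation; the ketone can enolise only towards its CH2 side, so a single silyl enol ether forms while the tertiary OH is capped as its TMS ether.

Step 8
Reactants: 1 isoprene; 2 acrolein
Product: 11 (1R)-4-methylcyclohex-3-ene-1-carbaldehyde
Conditions: (5S)-5-benzyl-2,2,3-trimethylimidazolidin-4-one·HCl (10 mol%), MeCN/H2O 95:5, 23 °C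
Reagents that add atoms: none
Why: The same iminium-ion Diels–Alder reaction with the antipodal catalyst, which exposes the opposite face of the iminium ion and sets the (R) centre of ring B.

Step 9
Reactants: 11 (1R)-4-methylcyclohex-3-ene-1-carbaldehyde
Product: 12 1-[(1R)-4-methylcyclohex-3-en-1-yl]ethan-1-ol (both carbinol epimers)
Conditions: MeMgBr, Et2O, −78 to 0 °C; then aq NH4Cl
Reagents that add atoms: methylmagnesium bromide, C[Mg]Br
Why: Grignard 1,2-addition; the carbinol centre is removed in step 10.

Step 10
Reactants: 12 1-[(1R)-4-methylcyclohex-3-en-1-yl]ethan-1-ol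
Product: 13 1-[(1R)-4-methylcyclohex-3-en-1-yl]ethan-1-one
Conditions: Pr4N[RuO4] (5 mol%), NMO, 4 Å MS, CH2Cl2, 23 °C
Reagents that add atoms: none
Why: Ley–Griffith oxidation under neutral conditions keeps the α stereocentre.

Step 11
Reactants: 13 1-[(1R)-4-methylcyclohex-3-en-1-yl]ethan-1-one
Product: 15 2-methyl-2-[(1R)-4-methylcyclohex-3-en-1-yl]oxirane (both epimers at the oxirane carbon), via chlorohydrin lithium alkoxide 14 (not isolated)
Conditions: ICH2Cl, n-BuLi, THF, −78 °C; then warm to 23 °C
Reagents that add atoms: chloroiodomethane, ClCI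
Why: Chloromethyllithium, made in situ by iodine–lithium exchange, adds to the ketone at −78 °C faster than the ketone enolises (α centre kept), and the chlorohydrin alkoxide closes to the epoxide on warming (intramolecular Williamson reaction); the new oxirane centre is removed in step 12.

Step 12
Reactants: 15 2-methyl-2-[(1R)-4-methylcyclohex-3-en-1-yl]oxirane
Product: 16 2-[(1R)-4-methylcyclohex-3-en-1-yl]prop-2-en-1-ol
Conditions: diethylaluminium 2,2,6,6-tetramethylpiperidide (from 2,2,6,6-tetramethylpiperidine, n-BuLi, Et2AlCl; 3 equiv), toluene, 0 to 23 °C; then 1 M HCl, 0 °C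
Reagents that add atoms: none
Why: Aluminium amide-promoted isomerisation of an epoxide to an allylic alcohol (syn β-elimination); the bulky amide takes a proton from the unhindered methyl group and not from the ring methine, giving the 2-substituted allyl alcohol without touching the stereocentre.

Step 13
Reactants: 16 2-[(1R)-4-methylcyclohex-3-en-1-yl]prop-2-en-1-ol
Product: 17 methyl 2-[(1R)-4-methylcyclohex-3-en-1-yl]prop-2-en-1-yl carbonate
Conditions: ClCO2Me, pyridine, DMAP (5 mol%), CH2Cl2, 0 °C
Reagents that add atoms: methyl chloroformate, COC(=O)Cl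
Why: Acylation of the primary allylic alcohol with a chloroformate gives the carbonate needed for ionisation by palladium and makes the side-chain alkene electron-poor.

Step 14
Reactants: 17 methyl 2-[(1R)-4-methylcyclohex-3-en-1-yl]prop-2-en-1-yl carbonate
Product: 20 methyl 2-[(1R,3R,4S)-3-bromo-4-hydroxy-4-methylcyclohexyl]prop-2-en-1-yl carbonate, via selenide adduct 18 (not isolated), via bromo trifluoroacetate 19 (not isolated)
Conditions: (PhSe)2 (10 mol%), N-fluoro-2,4,6-trimethylpyridinium tetrafluoroborate (1.3 equiv), CF3CO2Li (3 equiv), 4 Å MS, MeCN, 0 °C, LiBr (1.2 equiv in MeCN) added over 6 h; then NaHCO3, MeOH, 0 °C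
Reagents that add atoms: lithium bromide, [Li+].[Br-]; lithium trifluoroacetate, [Li+].[O-]C(=O)C(F)(F)F
Why: Proposed new method: selenium redox catalysis for a net syn-oxybromination; the divalent selenium electrophile PhSeOCOCF3 (from (PhSe)2 and the N–F oxidant) adds anti and Markovnikov across the ring alkene in the trans-diaxial sense (trifluoroacetate axial on the tertiary carbon and cis to the side chain, selenium axial on the secondary carbon) to give 18; the N–F oxidant then raises the alkyl selenide to a tetravalent fluoroselenonium ion, whose selenium is displaced by bromide with inversion along the axial trajectory, so bromine ends equatorial and cis to the oxygen (19) and divalent selenium is returned; trifluoroacetate is used in place of water because it cannot act as a neighbouring group (no epoxide or acyloxonium, hence no retention) and the dry medium avoids selenoxide syn-elimination; slow addition of LiBr and the weakest N–F oxidant keep bromide oxidation (anti-addition background) low, and the carbonate-bearing alkene is too electron-poor to compete; bicarbonate methanolysis then cleaves only the trifluoroacetate. The closest known reaction types are the selenium-redox-catalysed syn-dichlorination of alkenes and the stoichiometric bromodeselenation of alkyl phenyl selenides with inversion.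

Step 15
Reactants: 10 trimethyl({(3S,6R)-6-methyl-3-(prop-1-en-2-yl)-6-[(trimethylsilyl)oxy]cyclohex-1-en-1-yl}oxy)silane (1.2 equiv); 20 methyl 2-[(1R,3R,4S)-3-bromo-4-hydroxy-4-methylcyclohexyl]prop-2-en-1-yl carbonate
Product: 22 (2R,3S,6R)-2-{2-[(1R,3R,4S)-3-bromo-4-hydroxy-4-methylcyclohexyl]prop-2-en-1-yl}-6-hydroxy-6-methyl-3-(prop-1-en-2-yl)cyclohexan-1-one, via trimethylsilyl ether ketone 21 (not isolated)
Conditions: Pd2(dba)3 (2.5 mol%), 1,2-bis(diphenylphosphino)ethane (6 mol%), Bu4N[Ph3SiF2] (30 mol%), THF, 23 °C; then 1 M HCl, THF, 0 °C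
Reagents that add atoms: none
Why: Tsuji–Trost allylic alkylation: zerovalent palladium ionises the carbonate to a 2-substituted π-allyl complex with loss of CO2, the methoxide released (helped by the fluoride source) unmasks the enolate regiospecifically from the silyl enol ether, and the C–C bond forms anti to the neighbouring isopropenyl group to give the trans-2,3-disubstituted ketone, which is also the more stable epimer; dilute acid then cleaves the tertiary TMS ether.

Step 16
Reactants: 22 (2R,3S,6R)-2-{2-[(1R,3R,4S)-3-bromo-4-hydroxy-4-methylcyclohexyl]prop-2-en-1-yl}-6-hydroxy-6-methyl-3-(prop-1-en-2-yl)cyclohexan-1-one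
Product: 23 (1R,2R,3R,4S)-3-{2-[(1R,3R,4S)-3-bromo-4-hydroxy-4-methylcyclohexyl]prop-2-en-1-yl}-1-methyl-4-(prop-1-en-2-yl)cyclohexane-1,2-diol
Conditions: Me4NBH(OAc)3 (5 equiv), AcOH/MeCN 1:1, −20 to 0 °C
Reagents that add atoms: none
Why: Hydroxyl-directed (Saksena–Evans) reduction: the axial tertiary OH exchanges onto boron and delivers hydride internally to the same face of the neighbouring ketone, so the new OH is axial, trans to the tertiary OH and cis to the side chain, while alkenes and the bromide are left alone.

**Compound list**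
1 | isoprene (2-methylbuta-1,3-diene) | C=CC(C)=C | starting material
2 | acrolein (prop-2-enal) | C=CC=O | starting material
3 | (1S)-4-methylcyclohex-3-ene-1-carbaldehyde | O=C[C@H]1CCC(C)=CC1 | intermediate
4 | 1-[(1S)-4-methylcyclohex-3-en-1-yl]ethan-1-ol (carbinol epimers) | CC(O)[C@H]1CCC(C)=CC1 | intermediate
5 | 1-[(1S)-4-methylcyclohex-3-en-1-yl]ethan-1-one | CC(=O)[C@H]1CCC(C)=CC1 | intermediate
6 | (4S)-1-methyl-4-(prop-1-en-2-yl)cyclohex-1-ene, (S)-limonene | CC(=C)[C@H]1CCC(C)=CC1 | intermediate
7 | (4S)-1-methyl-4-(prop-1-en-2-yl)-7-oxabicyclo[4.1.0]heptane, limonene 1,2-oxide (cis/trans mixture, not isolated) | CC(=C)[C@H]1CCC2(C)OC2C1 | intermediate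
8 | (1R,2R,4S)-1-methyl-4-(prop-1-en-2-yl)cyclohexane-1,2-diol | C1[C@@H](C(=C)C)CC[C@@](C)(O)[C@@H]1O | intermediate
9 | (2R,5S)-2-hydroxy-2-methyl-5-(prop-1-en-2-yl)cyclohexan-1-one | C1[C@@H](C(=C)C)CC[C@@](C)(O)C1=O | intermediate
10 | trimethyl({(3S,6R)-6-methyl-3-(prop-1-en-2-yl)-6-[(trimethylsilyl)oxy]cyclohex-1-en-1-yl}oxy)silane | C1(=C[C@@H](C(=C)C)CC[C@@]1(C)O[Si](C)(C)C)O[Si](C)(C)C | intermediate
11 | (1R)-4-methylcyclohex-3-ene-1-carbaldehyde | O=C[C@@H]1CCC(C)=CC1 | intermediate
12 | 1-[(1R)-4-methylcyclohex-3-en-1-yl]ethan-1-ol (carbinol epimers) | CC(O)[C@@H]1CCC(C)=CC1 | intermediate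
13 | 1-[(1R)-4-methylcyclohex-3-en-1-yl]ethan-1-one | CC(=O)[C@@H]1CCC(C)=CC1 | intermediate
14 | lithium 1-chloro-2-[(1R)-4-methylcyclohex-3-en-1-yl]propan-2-olate (epimers, not isolated) | [Li+].CC([O-])(CCl)[C@@H]1CCC(C)=CC1 | intermediate
15 | 2-methyl-2-[(1R)-4-methylcyclohex-3-en-1-yl]oxirane (epimers at the oxirane carbon) | CC2(CO2)[C@@H]1CCC(C)=CC1 | intermediate
16 | 2-[(1R)-4-methylcyclohex-3-en-1-yl]prop-2-en-1-ol | OCC(=C)[C@@H]1CCC(C)=CC1 | intermediate
17 | methyl 2-[(1R)-4-methylcyclohex-3-en-1-yl]prop-2-en-1-yl carbonate | COC(=O)OCC(=C)[C@@H]1CCC(C)=CC1 | intermediate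
18 | (1S,2S,4R)-4-{3-[(methoxycarbonyl)oxy]prop-1-en-2-yl}-1-methyl-2-(phenylselanyl)cyclohexyl trifluoroacetate (not isolated) | COC(=O)OCC(=C)[C@@H]1CC[C@](C)(OC(=O)C(F)(F)F)[C@@H]([Se]c2ccccc2)C1 | intermediate
19 | (1S,2R,4R)-2-bromo-4-{3-[(methoxycarbonyl)oxy]prop-1-en-2-yl}-1-methylcyclohexyl trifluoroacetate (not isolated) | COC(=O)OCC(=C)[C@@H]1CC[C@](C)(OC(=O)C(F)(F)F)[C@H](Br)C1 | intermediate
20 | methyl 2-[(1R,3R,4S)-3-bromo-4-hydroxy-4-methylcyclohexyl]prop-2-en-1-yl carbonate | COC(=O)OCC(=C)[C@@H]1CC[C@](C)(O)[C@H](Br)C1 | intermediate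
21 | (2R,3S,6R)-2-{2-[(1R,3R,4S)-3-bromo-4-hydroxy-4-methylcyclohexyl]prop-2-en-1-yl}-6-methyl-3-(prop-1-en-2-yl)-6-[(trimethylsilyl)oxy]cyclohexan-1-one (not isolated) | C=C(C[C@@H]1[C@@H](C(=C)C)CC[C@@](C)(O[Si](C)(C)C)C1=O)[C@@H]1CC[C@](C)(O)[C@H](Br)C1 | intermediate
22 | (2R,3S,6R)-2-{2-[(1R,3R,4S)-3-bromo-4-hydroxy-4-methylcyclohexyl]prop-2-en-1-yl}-6-hydroxy-6-methyl-3-(prop-1-en-2-yl)cyclohexan-1-one | C=C(C[C@@H]1[C@@H](C(=C)C)CC[C@@](C)(O)C1=O)[C@@H]1CC[C@](C)(O)[C@H](Br)C1 | intermediate
23 | (1R,2R,3R,4S)-3-{2-[(1R,3R,4S)-3-bromo-4-hydroxy-4-methylcyclohexyl]prop-2-en-1-yl}-1-methyl-4-(prop-1-en-2-yl)cyclohexane-1,2-diol | C=C(C[C@@H]1[C@@H](C(=C)C)CC[C@@](C)(O)[C@@H]1O)[C@@H]1CC[C@](C)(O)[C@H](Br)C1 | target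

**Step count**
Total: 16 steps. Longest linear sequence: 9 steps (steps 1–7, 15, 16; the ring B branch, steps 8–14, 15, 16, is equally long).

**Three steps most likely to fail**

Step 14 (the proposed new method). The N–F oxidant may oxidise bromide and give anti-addition products, or the tetravalent selenium intermediate may eliminate instead of being displaced at the hindered secondary carbon. The fallback uses known stoichiometric chemistry in separate operations. It sets out from 17. PhSeBr and AgOCOCF3 in CH2Cl2 at −78 °C (anti trifluoroacetoxyselenenylation) give the selenide adduct 18, this time isolated. Br2 (1.05 equiv) in CH2Cl2 at −78 °C converts the selenide at once into its selenium dibromide; cyclohexene is then added to trap the PhSeBr that is released, and on warming to 0 °C bromide displaces selenium with inversion (bromodeselenation) to give 19. NaHCO3 in MeOH as in step 14 gives 20, where the route is rejoined. No compound outside the list is made (F0).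

Step 15 (fragment union). Ionisation or C–C bond formation may be slow at the hindered enolate carbon, and O-allylation by the ring B tertiary alkoxide or double allylation may compete. The fallback replaces the π-allyl coupling by a stoichiometric enolate alkylation and sets out from 20 and 10. K2CO3 in MeOH at 0 °C removes the methyl carbonate of 20 to give 2-[(1R,3R,4S)-3-bromo-4-hydroxy-4-methylcyclohexyl]prop-2-en-1-ol F1. CBr4 and PPh3 in CH2Cl2 at 0 °C convert only the primary allylic OH into the bromide (1S,2R,4R)-2-bromo-4-(3-bromoprop-1-en-2-yl)-1-methylcyclohexan-1-ol F2. MeLi in THF at 0 °C cleaves the enol silyl ether of 10 to the regiodefined enolate lithium (3S,6R)-6-methyl-3-(prop-1-en-2-yl)-6-[(trimethylsilyl)oxy]cyclohex-1-en-1-olate F3. F3 is alkylated with F2 in THF/DMPU at −78 to −20 °C, again anti to the isopropenyl group, and gives 21, where the route is rejoined; acid treatment as in step 15 then gives 22.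

Step 16 (directed reduction). The hindered tertiary OH may exchange onto boron too slowly, so that nothing happens, and an undirected hydride would attack anti to the axial C–O bond and give the cis-diol. The fallback replaces ligand exchange on boron by a covalently tethered hydride and sets out from 22. ClSiHMe2 and imidazole in DMF at 0 °C silylate both tertiary hydroxyls to give (2R,3S,6R)-2-{2-[(1R,3R,4S)-3-bromo-4-[(dimethylsilyl)oxy]-4-methylcyclohexyl]prop-2-en-1-yl}-6-[(dimethylsilyl)oxy]-6-methyl-3-(prop-1-en-2-yl)cyclohexan-1-one F4. Bu4NF in THF at −20 to 23 °C forms a hydridosilicate on the ring A oxygen, which transfers hydride intramolecularly to the same face of the ketone (fluoride-promoted intramolecular hydrosilylation), and then strips both silyl groups; the route is rejoined at 23.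

**Further compounds**
F0 | step 14 | none | none
F1 | step 15 | 2-[(1R,3R,4S)-3-bromo-4-hydroxy-4-methylcyclohexyl]prop-2-en-1-ol | OCC(=C)[C@@H]1CC[C@](C)(O)[C@H](Br)C1
F2 | step 15 | (1S,2R,4R)-2-bromo-4-(3-bromoprop-1-en-2-yl)-1-methylcyclohexan-1-ol | BrCC(=C)[C@@H]1CC[C@](C)(O)[C@H](Br)C1
F3 | step 15 | lithium (3S,6R)-6-methyl-3-(prop-1-en-2-yl)-6-[(trimethylsilyl)oxy]cyclohex-1-en-1-olate | C1(=C[C@@H](C(=C)C)CC[C@@]1(C)O[Si](C)(C)C)[O-].[Li+]
F4 | step 16 | (2R,3S,6R)-2-{2-[(1R,3R,4S)-3-bromo-4-[(dimethylsilyl)oxy]-4-methylcyclohexyl]prop-2-en-1-yl}-6-[(dimethylsilyl)oxy]-6-methyl-3-(prop-1-en-2-yl)cyclohexan-1-one | C=C(C[C@@H]1[C@@H](C(=C)C)CC[C@@](C)(O[SiH](C)C)C1=O)[C@@H]1CC[C@](C)(O[SiH](C)C)[C@H](Br)C1
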